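## Structural features

Vitrofolal B (15) is a 1-arylnaphthalene. Ring A is C1 to C4 with C4a and C8a, ring B is C5 to C8 with the same two fusion carbons, and the 3,4-dimethoxyphenyl ring C is attached to C1 by one biaryl bond. Ring A carries three adjacent substituents (ring C at C1, OH at C2, CHO at C3) and ring B carries two (OH at C7, OMe at C8). Substituted positions therefore run without a gap from C7 over C8, C8a and C1 to C3, and the C8 methoxy group faces ring C across the peri bay. There is no stereocentre, so none stand next to each other, and ring C has only hydrogen at its ortho positions, so the C1–C1' axis should not be configurationally stable. The one sp3 stereocentre met on the way (C1 of 12 and 13) is racemic and disappears on aromatisation. The fragile groups are the aldehyde (hydrogen-bonded to the C2 hydroxyl), two electron-rich naphthol units that oxidise easily, and the methyl ethers, of which the C8 one sits beside the phenol that is unmasked last. The real difficulty is regiochemical and steric: ring B is 1,2,3,4-tetrasubstituted, the C7 oxygen must be told apart from three methoxy groups, and a direct biaryl coupling at C1 would join a carbon flanked by an ortho oxygen and a peri methoxy group. The key step uses the fact that C1 is a single carbon, bearing ring C, between C8a of ring B and the oxygenated C2. An aryldiazomethane places exactly such a carbon between the aryl carbon and the carbonyl carbon of a 1-indanone, so C1 enters as an uncrowded sp3 centre and the ketone oxygen becomes the C2 hydroxyl.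

## Logic of the disconnections

**15 ⇒ 14.** Only the O7–H bond is changed, into an O7–C bond to a secondary alkyl group. The free C7 phenol would not tolerate the hydride base, the quinone oxidant or the diazo reagent used earlier, and it must stay distinguishable from three methyl ethers. The gain is a precursor with one acidic, chelated hydroxyl group. The forward step must break a secondary alkyl–oxygen bond and leave every methyl–oxygen bond intact, including the neighbouring one at C8.

**14 ⇒ 13.** No skeletal bond is cut. Hydrogen is returned to C1 and C4, so ring A goes back to the dihydro level. C1 becomes sp3, the peri strain is relieved, and ring A becomes a β-dicarbonyl system open to enolate chemistry. The forward step needs an oxidant that removes exactly two hydrogens and spares the naphthol it creates.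

**13 ⇒ 12.** The bond between C3 and the formyl carbon is cut. This removes the last one-carbon substituent and leaves a plain ketone with two different α positions. The forward acylation must end at C3 although C1 is the more acidic site, so it must run reversibly. Then the only product able to rest as a stabilised enolate is collected.

**12 ⇒ 7 + 10.** Both ring bonds of C1 are cut, C1–C2 and C1–C8a. This is the most simplifying cut: the molecule falls into two fragments of similar size, ring C leaves with C1, and the six-membered ring shrinks to a five-membered ketone. In that ketone C7a, C7 and C6 map onto C8a, C8 and C7. The forward step demands addition to a hindered, deactivated carbonyl group and then migration of the ring carbon in preference to the methylene carbon.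

**10 ⇒ 9.** Two N–H bonds are restored. The labile diazo function is traced to a condensation product that can be dehydrogenated in the cold. The forward step must deliver a solution free of base, salts and unreacted 9, all of which would disable the Lewis acid of the key step.

**9 ⇒ 8.** The C=N bond is cut, which leads to a commercial aldehyde. The forward condensation must stop after one carbonyl has reacted per hydrazine.

**7 ⇒ 6.** The C–H bond at the ring position that becomes C5 is exchanged for C–Br. The halogen has no role in the target. It is the blocking group that makes the next cut regiochemically possible. The forward reduction must remove it without touching the aryl ketone.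

**6 ⇒ 5.** The bond between the carbonyl carbon (future C2) and the ring carbon (future C8a) is cut. This is the very bond that later migrates, so it serves only to place the carbonyl next to the methoxy-flanked carbon. The gain is an open-chain acid. The forward acylation must enter the crowded position ortho to the methoxy group, which is possible only because the para position is occupied.

**5 ⇒ 4.** The C–Br bond is cut. The forward halogenation must go para to the methoxy group, which requires the phenol to be alkylated already, because a free phenol would direct ortho to itself.

**4 ⇒ 1 + 2.** The O–C(secondary alkyl) bond is cut, giving two commercial materials. The carboxyl group of 1 is alkylated too, so the forward step passes through 3 and includes a hydrolysis in the same flask.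

## Other disconnections considered

**Alternative 1:** The cut is the C2–C3 bond of ring A.
- **Key step:** The substrate is the enyne A1. Ring B carries at C8a the enol acetate of a diarylacetaldehyde (C1=C2) and at C4a the alkyne C4≡C3 with its silyloxymethyl group. PtCl2 in toluene would make the alkyne electrophilic and C2 would attack C3 in a 6-endo-dig closure. Proton loss from C2 with protodemetalation at C4 would then give the naphthyl acetate A2.
- **In favour:** Ring A arrives aromatic, with oxygen on C2 and the future formyl carbon on C3. The connectivity of A1 leaves no doubt about which carbon ends where, and no energetic reagent is involved. On regiochemical certainty and on safety this plan is better than the chosen one.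
- **Against:** The crowding is only moved into A1. A1 needs the same 1,2,3,4-tetrasubstituted ring B, and in addition a diaryl-substituted enol acetate built ortho to the methoxy group and an alkyne on the other side. An enol acetate is a weak π-nucleophile, 5-exo attack at C4 competes, and the propargylic C–O bond can ionise on divalent platinum.
- **Comparison:** After A2 four operations remain (acetate and silyl cleavage, alcohol oxidation, debenzylation beside an aldehyde) against three in the chosen plan. A1 itself should cost distinctly more steps than 7 plus 10. The plan is mechanistically cleaner but longer, and less simplifying at the key cut, since only one bond is formed.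

**Alternative 2:** The cuts are C4–C4a and C1–C8a.
- **Key step:** Lithium 2,2,6,6-tetramethylpiperidide would convert the methyl group of the aroyl enol ether A3 into a dienolate. It would also convert the bromoarene A4 into a 3-methoxyaryne. The dienolate terminus would bond to C4a, the aryl anion at C8a would add to the ketone, and acidic work-up would dehydrate to the naphthoate A5.
- **In favour:** Two bonds and an aromatic ring A form in one operation from two small fragments, which equals the chosen plan in bonds formed and beats it in convergence and oxidation level. The methoxy group adjacent to the aryne directs the nucleophile to the distal carbon, a control element at least as dependable as a migratory preference. A4 is one alkylation away from a commercial bromophenol, so the route could be shorter overall.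
- **Against:** One strong base must generate two reactive partners at matched rates. The aryne is also trapped by the amide base. A3 offers an ester, a ketone and a conjugate acceptor to every anion present. The ring-closing addition goes to a hindered, donor-deactivated ketone. A3 is a tetrasubstituted alkene that is not trivial to prepare.
- **Comparison:** After A5 the ester must be reduced and reoxidised, and the C2 methyl ether removed beside three others. Chelation to the C3 carbonyl makes this possible together with the isopropyl cleavage, so the three closing steps equal the chosen plan. The balance is better step economy on paper against a key step with more competing pathways.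

**Alternative 3:** The cuts are C1–C2 and C2–C3, so C2 is the inserted carbon.
- **Key step:** Ketone 7 would take up the aryl Grignard reagent and lose water to give the arylindene A6. Dibromocarbene from CHBr3 and KOt-Bu would add to its double bond to give the gem-dibromocyclopropane A7. Warming would open A7 with loss of HBr to the bromonaphthalene A8.
- **In favour:** Ring C is attached by an ordinary carbonyl addition, and the position of the inserted carbon is fixed by the cyclopropane, so no migration competes (better than the chosen plan). Ring A arrives aromatic, and the reagents are cheap and free of diazo hazards (better on safety). It shares 7, so the front end is equal.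
- **Against:** The inserted carbon brings bromine where oxygen is needed. The C2 bromide, shielded by ring C, must be turned into a hydroxyl group, then protected, C3 formylated by directed metalation, and two groups removed. That is roughly five steps after A8 against three after 12. The alkene of A6 is trisubstituted and peri-crowded, and KOt-Bu can deprotonate the indene CH2, which would shift the double bond before the carbene arrives.
- **Comparison:** The plan is more predictable in its key bond formation but leaves the oxidation pattern of ring A largely undone, so it is clearly longer.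

Key step: step 7

Assumption: rotation about the C1–C1' bond is taken to be fast at room temperature, so 15 is treated as achiral; 13 is drawn as its chelated Z enol, one of several tautomers.

## Route

Step 1
Reactants: 1 3-(4-hydroxy-3-methoxyphenyl)propanoic acid; 2 2-bromopropane
Product: 4 3-[3-methoxy-4-(propan-2-yloxy)phenyl]propanoic acid, via isopropyl ester 3 (not isolated)
Conditions: 2 (3 equiv), K2CO3, DMF, 60 °C; then aq NaOH, MeOH, 50 °C; aq HCl
Reagents that add atoms: 2-bromopropane CC(C)Br; sodium hydroxide [Na+].[OH-]
Why: Williamson ether synthesis; the carboxylate is alkylated as well, so both sites are alkylated on purpose and ester 3 is saponified in the same flask. The isopropyl ether tolerates bromination, hydrogenolysis, Sc(OTf)3, NaH and DDQ and can later be removed beside methyl ethers.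

Step 2
Reactants: 4 3-[3-methoxy-4-(propan-2-yloxy)phenyl]propanoic acid
Product: 5 3-[2-bromo-5-methoxy-4-(propan-2-yloxy)phenyl]propanoic acid
Conditions: NBS, MeCN, 0 °C → rt, dark
Reagents that add atoms: N-bromosuccinimide O=C1CCC(=O)N1Br
Why: Electrophilic aromatic bromination; in 3,4-dialkoxyphenylalkanes the carbon para to the 3-alkoxy group and ortho to the side chain is the usual site of attack, since the para position of the other oxygen is occupied by the chain. The bromine blocks the carbon at which ring closure would otherwise occur.

Step 3
Reactants: 5 3-[2-bromo-5-methoxy-4-(propan-2-yloxy)phenyl]propanoic acid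
Product: 6 4-bromo-7-methoxy-6-(propan-2-yloxy)-2,3-dihydro-1H-inden-1-one
Conditions: P2O5/MeSO3H (1:10 w/w), rt; ice
Reagents that add atoms: none
Why: Intramolecular Friedel–Crafts acylation through the mixed anhydride or acylium ion; with the para site blocked, the only carbon that can close a five-membered ring lies between the side chain and the methoxy group, which activates it as an ortho donor. Room temperature and short contact limit acid-induced loss of the isopropyl group or the bromine.

Step 4
Reactants: 6 4-bromo-7-methoxy-6-(propan-2-yloxy)-2,3-dihydro-1H-inden-1-one
Product: 7 7-methoxy-6-(propan-2-yloxy)-2,3-dihydro-1H-inden-1-one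
Conditions: H2 (1 atm), Pd/C, NaOAc, MeOH, rt
Reagents that add atoms: none
Why: Catalytic hydrogenolysis of an aryl bromide; NaOAc takes up HBr, so the medium stays non-acidic and the donor-substituted aryl ketone is not reduced at the benzylic position. The alkyl ethers are inert.

Step 5
Reactants: 8 3,4-dimethoxybenzaldehyde
Product: 9 (E)-(3,4-dimethoxybenzylidene)hydrazine
Conditions: N2H4·H2O (10 equiv), EtOH, rt → 50 °C, 8 added slowly
Reagents that add atoms: hydrazine NN
Why: Hydrazone condensation; a large excess of hydrazine and inverse addition suppress reaction of 9 with a second aldehyde. 9 is used without storage.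

Step 6
Reactants: 9 (E)-(3,4-dimethoxybenzylidene)hydrazine
Product: 10 4-(diazomethyl)-1,2-dimethoxybenzene (kept as a cold, titrated solution, never concentrated)
Conditions: MnO2 (activated), MgSO4, CH2Cl2, 0 °C, dark; cold filtration under Ar
Reagents that add atoms: none
Why: Dehydrogenation of a hydrazone to a diazoalkane on MnO2; the oxidant is filtered off, so the solution holds no base or salt that would bind Sc(OTf)3. A donor-substituted aryldiazomethane is heat- and acid-labile, so it is made in the cold and not by hot base-induced cleavage of a sulfonylhydrazone.

Step 7
Reactants: 7 7-methoxy-6-(propan-2-yloxy)-2,3-dihydro-1H-inden-1-one; 10 4-(diazomethyl)-1,2-dimethoxybenzene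
Product: 12 1-(3,4-dimethoxyphenyl)-8-methoxy-7-(propan-2-yloxy)-3,4-dihydronaphthalen-2(1H)-one (racemic), via diazonium alkoxide 11 (not isolated)
Conditions: Sc(OTf)3 (15 mol %), CH2Cl2–toluene, −20 → 0 °C, Ar; 10 (2–3 equiv) by syringe pump
Reagents that add atoms: none
Why: Sc(OTf)3 polarises the carbonyl group of 7, the nucleophilic diazo carbon of 10 adds to it (new bond C1–C2, naphthalene numbering) and the diazonium alkoxide 11 results. In the rotamer of 11 whose C–N2 bond lies antiperiplanar to the bond between the carbinol carbon and ring B, C8a shifts onto the diazo carbon while N2 departs (new bond C1–C8a) and the alkoxide folds back to the C2 ketone. The closest known reaction type is the Lewis acid catalysed homologation of cyclic ketones with aryldiazomethanes (Büchner–Curtius–Schlotterbeck reaction with a Tiffeneau–Demjanov-type shift), and aryl shifts of this kind are familiar from the enlargement of benzo-fused five-membered ketones such as isatins and from the deamination of 1-(aminomethyl)indan-1-ols. Ring A is not closed by a cyclisation: the existing five-membered ring is enlarged to six members by insertion of one carbon through a 1,2-shift. The new stereocentre C1 forms without any controlling element, so 12 is racemic, which is harmless because C1 becomes sp2 in step 9. The step needs migration of C8a in preference to the CH2 group, ketone formation in preference to epoxide closure, and a single insertion. The first is supported by the ability of the aryl carbon to bridge in a phenonium-like transition state stabilised by the ortho methoxy group (C8), whereas the CH2 group offers only a σ bond; the isopropoxy group is meta to C8a and is electronically a bystander. A second insertion is held back because the carbonyl of 12 is flanked by the bulky aryl-bearing C1, and slow addition of cold 10 to the catalyst-bound ketone limits acid-induced self-decay of the diazoalkane.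

Step 8
Reactants: 12 1-(3,4-dimethoxyphenyl)-8-methoxy-7-(propan-2-yloxy)-3,4-dihydronaphthalen-2(1H)-one
Product: 13 (3Z)-1-(3,4-dimethoxyphenyl)-3-(hydroxymethylidene)-8-methoxy-7-(propan-2-yloxy)-3,4-dihydronaphthalen-2(1H)-one (racemic)
Conditions: NaH (3 equiv), HCO2Et (10 equiv), cat. EtOH, degassed THF, 0 °C → rt, Ar; cold aq HCl
Reagents that add atoms: ethyl formate CCOC=O
Why: Claisen-type formylation under equilibrating conditions; acylation at C1 or on oxygen gives products without an acidic proton, which ethoxide cleaves again, while attack through the minor C3 enolate gives a β-keto aldehyde that is withdrawn as its sodium enolate. This is the logic of formyl blocking of 2-substituted cyclohexanones. Air is excluded because the doubly benzylic C1 enolate autoxidises.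

Step 9
Reactants: 13 (3Z)-1-(3,4-dimethoxyphenyl)-3-(hydroxymethylidene)-8-methoxy-7-(propan-2-yloxy)-3,4-dihydronaphthalen-2(1H)-one
Product: 14 4-(3,4-dimethoxyphenyl)-3-hydroxy-5-methoxy-6-(propan-2-yloxy)naphthalene-2-carbaldehyde
Conditions: DDQ (1.05 equiv), 1,4-dioxane, rt
Reagents that add atoms: none
Why: Quinone dehydrogenation; 13 is a tautomer of a 1,4-dihydronaphthalene, so hydride loss from C4 (benzylic and para to the C7 alkoxy group) or C1 followed by proton loss aromatises ring A. One equivalent suffices, the chelated, formyl-deactivated naphthol is much less oxidisable than 13, and the C1 stereocentre vanishes here.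

Step 10
Reactants: 14 4-(3,4-dimethoxyphenyl)-3-hydroxy-5-methoxy-6-(propan-2-yloxy)naphthalene-2-carbaldehyde
Product: 15 vitrofolal B, 4-(3,4-dimethoxyphenyl)-3,6-dihydroxy-5-methoxynaphthalene-2-carbaldehyde
Conditions: BCl3 (4 equiv), CH2Cl2, −78 → 0 °C; H2O
Reagents that add atoms: none
Why: Lewis acid dealkylation of an aryl ether; BCl3 breaks the ionisable secondary alkyl–oxygen bond far faster than methyl–oxygen bonds, a selectivity well known for neighbouring isopropoxy and methoxy groups. No methoxy group stands ortho to the carbonyl, the one position where BCl3 demethylates readily. Extra equivalents are needed because the C2 hydroxyl and the aldehyde bind boron until work-up.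

## Compound list

1 | 3-(4-hydroxy-3-methoxyphenyl)propanoic acid | COc1cc(CCC(=O)O)ccc1O | starting material
2 | 2-bromopropane | CC(C)Br | starting material
3 | propan-2-yl 3-[3-methoxy-4-(propan-2-yloxy)phenyl]propanoate | COc1cc(CCC(=O)OC(C)C)ccc1OC(C)C | intermediate
4 | 3-[3-methoxy-4-(propan-2-yloxy)phenyl]propanoic acid | COc1cc(CCC(=O)O)ccc1OC(C)C | intermediate
5 | 3-[2-bromo-5-methoxy-4-(propan-2-yloxy)phenyl]propanoic acid | COc1cc(CCC(=O)O)c(Br)cc1OC(C)C | intermediate
6 | 4-bromo-7-methoxy-6-(propan-2-yloxy)-2,3-dihydro-1H-inden-1-one | O=C1CCc2c(Br)cc(OC(C)C)c(OC)c21 | intermediate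
7 | 7-methoxy-6-(propan-2-yloxy)-2,3-dihydro-1H-inden-1-one | O=C1CCc2ccc(OC(C)C)c(OC)c21 | intermediate
8 | 3,4-dimethoxybenzaldehyde | COc1ccc(C=O)cc1OC | starting material
9 | (E)-(3,4-dimethoxybenzylidene)hydrazine | COc1ccc(/C=N/N)cc1OC | intermediate
10 | 4-(diazomethyl)-1,2-dimethoxybenzene | COc1ccc(C=[N+]=[N-])cc1OC | intermediate
11 | 1-[diazonio(3,4-dimethoxyphenyl)methyl]-7-methoxy-6-(propan-2-yloxy)-2,3-dihydro-1H-inden-1-olate (scandium-bound in the flask, diastereomer mixture) | COc1ccc(C([N+]#N)C2([O-])CCc3ccc(OC(C)C)c(OC)c32)cc1OC | intermediate
12 | 1-(3,4-dimethoxyphenyl)-8-methoxy-7-(propan-2-yloxy)-3,4-dihydronaphthalen-2(1H)-one (racemic) | O=C1CCc2ccc(OC(C)C)c(OC)c2C1c1ccc(OC)c(OC)c1 | intermediate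
13 | (3Z)-1-(3,4-dimethoxyphenyl)-3-(hydroxymethylidene)-8-methoxy-7-(propan-2-yloxy)-3,4-dihydronaphthalen-2(1H)-one (racemic) | O/C=C1/Cc2ccc(OC(C)C)c(OC)c2C(c2ccc(OC)c(OC)c2)C1=O | intermediate
14 | 4-(3,4-dimethoxyphenyl)-3-hydroxy-5-methoxy-6-(propan-2-yloxy)naphthalene-2-carbaldehyde | COc1ccc(-c2c(O)c(C=O)cc3ccc(OC(C)C)c(OC)c23)cc1OC | intermediate
15 | vitrofolal B, 4-(3,4-dimethoxyphenyl)-3,6-dihydroxy-5-methoxynaphthalene-2-carbaldehyde | COc1ccc(-c2c(O)c(C=O)cc3ccc(O)c(OC)c23)cc1OC | target

## Step count and least certain steps

Total: 10 steps. Longest linear sequence: 8 steps (steps 1 to 4 and 7 to 10). Steps 5 and 6 form a two-step side branch.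

**Step 7 (key step).**
- **Risk:** The methylene carbon may migrate instead of the ring carbon. The rotamer needed for the aryl shift places ring C gauche to the methoxy-flanked ring B, so sterics oppose the electronic preference. If trivalent scandium chelates the carbonyl and the C8 methoxy oxygen, that donor is also weakened.
- **Second risk:** The conjugated, ortho-donor-substituted carbonyl may add the diazoalkane more slowly than the Lewis acid destroys it.
- **Fallback, from 7:** Wittig methylenation (Ph3P=CH2, THF) gives 7-methoxy-1-methylidene-6-(propan-2-yloxy)-2,3-dihydro-1H-indene F1. Oxidative rearrangement follows with PhI(OH)OTs in 95 % MeOH: trivalent iodine adds to the CH2 terminus and the aryl carbon shifts as iodobenzene leaves. This gives 8-methoxy-7-(propan-2-yloxy)-3,4-dihydronaphthalen-2(1H)-one F2. Palladium-catalysed ketone α-arylation at the more acidic benzylic C1 with 4-bromo-1,2-dimethoxybenzene (Pd(OAc)2, P(t-Bu)3, NaOt-Bu, toluene, 80 °C) comes back to the route at 12.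

**Step 8.**
- **Risk:** The substrate may be parked as its strongly stabilised C1 enolate, so that attack through C3 is too slow, with autoxidation at C1 as the competing drain.
- **Fallback, from 12:** Aromatisation comes first. DDQ in dioxane gives 1-(3,4-dimethoxyphenyl)-8-methoxy-7-(propan-2-yloxy)naphthalen-2-ol F3. MOMCl with i-Pr2NEt gives 1-(3,4-dimethoxyphenyl)-8-methoxy-2-(methoxymethoxy)-7-(propan-2-yloxy)naphthalene F4. Directed ortho-lithiation at C3 (n-BuLi, TMEDA, THF, 0 °C), the reaction routinely used on 1-aryl-2-(methoxymethoxy)naphthalenes, and a DMF quench give 4-(3,4-dimethoxyphenyl)-5-methoxy-3-(methoxymethoxy)-6-(propan-2-yloxy)naphthalene-2-carbaldehyde F5. HCl in MeOH removes the acetal and the route is rejoined at 14.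

**Step 3.**
- **Risk:** The strongly acidic medium may strip the isopropyl group. It may also transfer the blocking bromine, whose carbon is para to the methoxy group and open to ipso attack, which would open the unwanted ring closure.
- **Fallback, from 5:** (COCl)2 with catalytic DMF gives 3-[2-bromo-5-methoxy-4-(propan-2-yloxy)phenyl]propanoyl chloride F6. F6 is dissolved in 1,1,1,3,3,3-hexafluoropropan-2-ol at rt without any added acid. Hydrogen-bond activation of the preformed acyl chloride replaces the dehydrating superacid, and the route is rejoined at 6.

**Step 6.**
- **Risk:** The diazoalkane may decay before use, by nitrogen loss and coupling with itself or with leftover hydrazone. Oxidation may also be incomplete and leave a basic nitrogen compound that binds the catalyst of step 7.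
- **Fallback, from 8:** Condensation with TsNHNH2 in MeOH gives the storable N'-[(E)-(3,4-dimethoxyphenyl)methylidene]-4-methylbenzenesulfonohydrazide F7. Its sodium salt (NaOMe) is decomposed by a Bamford–Stevens reaction in toluene with BnEt3NCl at 40 °C. The solution is drawn off through a filter cannula into the cold flask of step 7 as it forms, which returns to 10.

**Step 10.**
- **Risk:** The C8 methyl ether may be lost after the isopropyl group. That ether is twisted out of plane by its two neighbours, and once O7 carries boron it lies within reach of an intramolecular Lewis acid.
- **Fallback, from 7 (change of protecting-group strategy):** MeSO3H in CH2Cl2 at 40 °C ionises only the secondary alkyl–oxygen bond and gives 6-hydroxy-7-methoxy-2,3-dihydro-1H-inden-1-one F8. Allyl bromide with K2CO3 gives 7-methoxy-6-(prop-2-en-1-yloxy)-2,3-dihydro-1H-inden-1-one F9. The conditions of steps 7 to 9 are then applied in turn: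
  - first 1-(3,4-dimethoxyphenyl)-8-methoxy-7-(prop-2-en-1-yloxy)-3,4-dihydronaphthalen-2(1H)-one F10;
  - then (3Z)-1-(3,4-dimethoxyphenyl)-3-(hydroxymethylidene)-8-methoxy-7-(prop-2-en-1-yloxy)-3,4-dihydronaphthalen-2(1H)-one F11;
  - then 4-(3,4-dimethoxyphenyl)-3-hydroxy-5-methoxy-6-(prop-2-en-1-yloxy)naphthalene-2-carbaldehyde F12.

  Deallylation with zerovalent palladium (Pd(PPh3)4, K2CO3, MeOH, rt) needs no Lewis acid and arrives at 15.

## Further compounds

F1 | step 7 | 7-methoxy-1-methylidene-6-(propan-2-yloxy)-2,3-dihydro-1H-indene | C=C1CCc2ccc(OC(C)C)c(OC)c21
F2 | step 7 | 8-methoxy-7-(propan-2-yloxy)-3,4-dihydronaphthalen-2(1H)-one | O=C1CCc2ccc(OC(C)C)c(OC)c2C1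
F3 | step 8 | 1-(3,4-dimethoxyphenyl)-8-methoxy-7-(propan-2-yloxy)naphthalen-2-ol | COc1ccc(-c2c(O)ccc3ccc(OC(C)C)c(OC)c23)cc1OC
F4 | step 8 | 1-(3,4-dimethoxyphenyl)-8-methoxy-2-(methoxymethoxy)-7-(propan-2-yloxy)naphthalene | COCOc1ccc2ccc(OC(C)C)c(OC)c2c1-c1ccc(OC)c(OC)c1
F5 | step 8 | 4-(3,4-dimethoxyphenyl)-5-methoxy-3-(methoxymethoxy)-6-(propan-2-yloxy)naphthalene-2-carbaldehyde | COCOc1c(C=O)cc2ccc(OC(C)C)c(OC)c2c1-c1ccc(OC)c(OC)c1
F6 | step 3 | 3-[2-bromo-5-methoxy-4-(propan-2-yloxy)phenyl]propanoyl chloride | COc1cc(CCC(=O)Cl)c(Br)cc1OC(C)C
F7 | step 6 | N'-[(E)-(3,4-dimethoxyphenyl)methylidene]-4-methylbenzenesulfonohydrazide | COc1ccc(/C=N/NS(=O)(=O)c2ccc(C)cc2)cc1OC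
F8 | step 10 | 6-hydroxy-7-methoxy-2,3-dihydro-1H-inden-1-one | O=C1CCc2ccc(O)c(OC)c21
F9 | step 10 | 7-methoxy-6-(prop-2-en-1-yloxy)-2,3-dihydro-1H-inden-1-one | O=C1CCc2ccc(OCC=C)c(OC)c21
F10 | step 10 | 1-(3,4-dimethoxyphenyl)-8-methoxy-7-(prop-2-en-1-yloxy)-3,4-dihydronaphthalen-2(1H)-one (racemic) | O=C1CCc2ccc(OCC=C)c(OC)c2C1c1ccc(OC)c(OC)c1
F11 | step 10 | (3Z)-1-(3,4-dimethoxyphenyl)-3-(hydroxymethylidene)-8-methoxy-7-(prop-2-en-1-yloxy)-3,4-dihydronaphthalen-2(1H)-one (racemic) | O/C=C1/Cc2ccc(OCC=C)c(OC)c2C(c2ccc(OC)c(OC)c2)C1=O
F12 | step 10 | 4-(3,4-dimethoxyphenyl)-3-hydroxy-5-methoxy-6-(prop-2-en-1-yloxy)naphthalene-2-carbaldehyde | COc1ccc(-c2c(O)c(C=O)cc3ccc(OCC=C)c(OC)c23)cc1OC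
A1 | alternative 1 | 2-[3-(benzyloxy)-6-{3-[(tert-butyldimethylsilyl)oxy]prop-1-yn-1-yl}-2-methoxyphenyl]-2-(3,4-dimethoxyphenyl)ethenyl acetate (E/Z mixture) | CC(=O)OC=C(c1ccc(OC)c(OC)c1)c1c(OC)c(OCc2ccccc2)ccc1C#CCO[Si](C)(C)C(C)(C)C
A2 | alternative 1 | 7-(benzyloxy)-3-{[(tert-butyldimethylsilyl)oxy]methyl}-1-(3,4-dimethoxyphenyl)-8-methoxynaphthalen-2-yl acetate | CC(=O)Oc1c(CO[Si](C)(C)C(C)(C)C)cc2ccc(OCc3ccccc3)c(OC)c2c1-c1ccc(OC)c(OC)c1
A3 | alternative 2 | methyl 4-(3,4-dimethoxyphenyl)-3-methoxy-2-methyl-4-oxobut-2-enoate (alkene geometry not fixed) | COC(=O)C(C)=C(OC)C(=O)c1ccc(OC)c(OC)c1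
A4 | alternative 2 | 4-bromo-2-methoxy-1-(propan-2-yloxy)benzene | COc1cc(Br)ccc1OC(C)C
A5 | alternative 2 | methyl 4-(3,4-dimethoxyphenyl)-3,5-dimethoxy-6-(propan-2-yloxy)naphthalene-2-carboxylate | COC(=O)c1cc2ccc(OC(C)C)c(OC)c2c(-c2ccc(OC)c(OC)c2)c1OC
A6 | alternative 3 | 3-(3,4-dimethoxyphenyl)-4-methoxy-5-(propan-2-yloxy)-1H-indene | COc1ccc(C2=CCc3ccc(OC(C)C)c(OC)c32)cc1OC
A7 | alternative 3 | gem-dibromocyclopropane adduct of A6, CBr2 bridging indene C2 and C3 (racemic, cis-fused by necessity) | COc1ccc(C23C(Cc4ccc(OC(C)C)c(OC)c42)C3(Br)Br)cc1OC
A8 | alternative 3 | 2-bromo-1-(3,4-dimethoxyphenyl)-8-methoxy-7-(propan-2-yloxy)naphthalene | COc1ccc(-c2c(Br)ccc3ccc(OC(C)C)c(OC)c23)cc1OC
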